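**Retrosynthetic overview** (germacrane numbering: ring C1–C10, lactone C12(=O)–O–C6, C13 = CH2OAc)
1. Target ⇒ open-chain enal / β-triflyloxy enoate 15. The C6–C7 bond is made by an intramolecular Ni/Cr-mediated addition in which the enoate β-carbon C7 reacts as a vinyl anion (an sp2 homoenolate, d3 equivalent) with the C6 aldehyde carbon.
2. Ring order: the ten-membered carbocycle closes first; the butenolide forms second, in the same flask, by lactonization of the C6 alkoxide onto the cis methyl ester.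
3. 15 ⇒ aldehyde 6 by two iterative, catalyst-controlled vinylogous Mukaiyama aldol additions of the prenal-derived dienol silane 8 (C8–C9, then C2–C3). These set C8, C2 and both E-trisubstituted alkenes.
4. 6 ⇒ methyl 3-silyloxypropanoate + methyl dimethoxyacetate by a one-flask Claisen condensation / Z-selective enol triflation.

Assumption: with SiCl4 the (R,R)-bisphosphoramide sends the dienol silane to the Re face of the bound aldehyde; if the sense is the opposite, the two catalyst antipodes are exchanged between steps 5 and 7.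
Catalyst shorthand: "bisphosphoramide" = MeN(CH2)5NMe-linked bis-phosphoric triamide, each P(=O) also bound to both nitrogens of N,N'-dimethyl-1,1'-binaphthyl-2,2'-diamine; (R,R)/(S,S) name the two binaphthyl axes.

**Step 1**
Reactants: 1 methyl 3-hydroxypropanoate
Product: 2 methyl 3-[(tert-butyldiphenylsilyl)oxy]propanoate
Conditions: TBDPSCl, imidazole, DMF, 0 °C → rt
Reagents that add atoms: tert-butyl(chloro)diphenylsilane, CC(C)(C)[Si](Cl)(c1ccccc1)c1ccccc1
Why: Imidazole-promoted silylation of the primary alcohol (silyl ether protection); TBDPS is chosen because it survives the acidic acetal hydrolysis of step 3 and is removed by fluoride in step 8.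

**Step 2**
Reactants: 2 methyl 3-[(tert-butyldiphenylsilyl)oxy]propanoate; 3 methyl 2,2-dimethoxyacetate
Product: 5 methyl (Z)-2-{[(tert-butyldiphenylsilyl)oxy]methyl}-4,4-dimethoxy-3-(triflyloxy)but-2-enoate, via chelated lithium enolate 4 (not isolated)
Conditions: LiN(i-Pr)2 (2.1 equiv), THF, −78 °C; 3, −78 → −20 °C; then Comins' reagent, −78 °C → rt; aq NH4Cl
Reagents that add atoms: Comins' reagent, N-(5-chloropyridin-2-yl)-1,1,1-trifluoro-N-[(trifluoromethyl)sulfonyl]methanesulfonamide, O=S(=O)(N(c1ccc(Cl)cn1)S(=O)(=O)C(F)(F)F)C(F)(F)F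
Why: Crossed Claisen condensation of the ester enolate with the more electrophilic α,α-dialkoxy ester gives the β-keto ester as its lithium-chelated U-shaped enolate, and O-sulfonylation of that chelate places the triflate cis to the ester (Z, CH(OMe)2 cis to CH2OSi), the geometry the final lactonization needs.

**Step 3**
Reactants: 5 methyl (Z)-2-{[(tert-butyldiphenylsilyl)oxy]methyl}-4,4-dimethoxy-3-(triflyloxy)but-2-enoate
Product: 6 methyl (Z)-2-{[(tert-butyldiphenylsilyl)oxy]methyl}-4-oxo-3-(triflyloxy)but-2-enoate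
Conditions: TFA/H2O/CH2Cl2, 0 °C → rt
Reagents that add atoms: water, O
Why: Acid-catalysed acetal hydrolysis; the vinyl triflate, methyl ester and TBDPS ether tolerate aqueous TFA and the tetrasubstituted alkene has no easy path for Z/E isomerization.

**Step 4**
Reactants: 7 3-methylbut-2-enal (prenal)
Product: 8 (E)-tert-butyldimethyl[(3-methylbuta-1,3-dien-1-yl)oxy]silane
Conditions: TBSOTf, Et3N, Et2O, 0 °C → rt
Reagents that add atoms: tert-butyldimethylsilyl trifluoromethanesulfonate, CC(C)(C)[Si](C)(C)OS(=O)(=O)C(F)(F)F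
Why: O-Silylation of the enal with γ-deprotonation (silyl dienol ether formation) gives the (E)-1-silyloxy diene that serves as the C5 unit in steps 5 and 7.

**Step 5**
Reactants: 6 methyl (Z)-2-{[(tert-butyldiphenylsilyl)oxy]methyl}-4-oxo-3-(triflyloxy)but-2-enoate (1.2 equiv); 8 (E)-tert-butyldimethyl[(3-methylbuta-1,3-dien-1-yl)oxy]silane
Product: 10 methyl (2Z,4S,6E)-2-{[(tert-butyldiphenylsilyl)oxy]methyl}-4-hydroxy-6-methyl-8-oxo-3-(triflyloxy)octa-2,6-dienoate, via masked chlorosilyl adduct 9 (not isolated)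
Conditions: SiCl4 (1.5 equiv), (S,S)-bisphosphoramide (5 mol %), i-Pr2NEt (10 mol %), CH2Cl2, −78 °C; then aq NaHCO3
Reagents that add atoms: none
Why: Proposed new method: a catalytic enantioselective vinylogous Mukaiyama aldol addition in which the phosphoramide-bound trichlorosilyl cation activates the conjugated aldehyde and the s-trans dienol silane attacks through its γ-carbon on the Si face (C8 = S, new alkene E), while chloride capture of the silyloxocarbenium ion keeps the product enal masked as an α-chloro silyl ether until work-up so it cannot compete for the nucleophile; the closest known reactions are the SiCl4/bisphosphoramide vinylogous aldol additions of ester-, ketone- and amide-derived silyl dienolates to conjugated aldehydes, the same catalyst's crossed aldehyde–aldehyde aldol (where this chlorohydrin masking operates), and oxazaborolidinone-promoted vinylogous aldol additions of aldehyde-derived silyl dienol ethers.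

**Step 6**
Reactants: 10 methyl (2Z,4S,6E)-2-{[(tert-butyldiphenylsilyl)oxy]methyl}-4-hydroxy-6-methyl-8-oxo-3-(triflyloxy)octa-2,6-dienoate
Product: 11 methyl (2Z,4S,6E)-2-{[(tert-butyldiphenylsilyl)oxy]methyl}-4-(methacryloyloxy)-6-methyl-8-oxo-3-(triflyloxy)octa-2,6-dienoate
Conditions: methacrylic anhydride, DMAP (cat.), pyridine, CH2Cl2, 0 °C
Reagents that add atoms: methacrylic anhydride, C=C(C)C(=O)OC(=O)C(C)=C
Why: DMAP-catalysed acylation (esterification) of the only free hydroxyl installs the C8 methacrylate with retention, under mild buffered conditions that avoid vinylogous β-elimination of the δ-acyloxy enal.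

**Step 7**
Reactants: 11 methyl (2Z,4S,6E)-2-{[(tert-butyldiphenylsilyl)oxy]methyl}-4-(methacryloyloxy)-6-methyl-8-oxo-3-(triflyloxy)octa-2,6-dienoate; 8 (E)-tert-butyldimethyl[(3-methylbuta-1,3-dien-1-yl)oxy]silane
Product: 13 methyl (2Z,4S,6E,8R,10E)-2-{[(tert-butyldiphenylsilyl)oxy]methyl}-8-hydroxy-4-(methacryloyloxy)-6,10-dimethyl-12-oxo-3-(triflyloxy)dodeca-2,6,10-trienoate, via masked chlorosilyl adduct 12 (not isolated)
Conditions: SiCl4 (1.5 equiv), (R,R)-bisphosphoramide (5 mol %), i-Pr2NEt (10 mol %), CH2Cl2, −78 °C; then aq NaHCO3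
Reagents that add atoms: none
Why: Proposed new method: the second vinylogous Mukaiyama aldol addition, run as in step 5 but with the antipodal catalyst so that the dienol silane adds to the Re face of the enal and sets C2 = R under catalyst control, independent of remote C8, again giving the E-alkene and an in-flask masked enal, which is essential here because substrate and product are enals of equal reactivity; closest known reactions as in step 5.

**Step 8**
Reactants: 13 methyl (2Z,4S,6E,8R,10E)-2-{[(tert-butyldiphenylsilyl)oxy]methyl}-8-hydroxy-4-(methacryloyloxy)-6,10-dimethyl-12-oxo-3-(triflyloxy)dodeca-2,6,10-trienoate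
Product: 15 methyl (2Z,4S,6E,8R,10E)-8-acetoxy-2-(acetoxymethyl)-4-(methacryloyloxy)-6,10-dimethyl-12-oxo-3-(triflyloxy)dodeca-2,6,10-trienoate, via diol 14 (not isolated)
Conditions: HF·pyridine, pyridine/THF, 0 °C → rt; then Ac2O, DMAP, 0 °C
Reagents that add atoms: acetic anhydride, CC(=O)OC(C)=O
Why: Fluoride-mediated desilylation of the primary TBDPS ether, then DMAP-catalysed acetylation of both hydroxyls in the same flask (protecting-group exchange/esterification); the triflate, enal and C8 ester are inert to buffered HF·pyridine and no stereocentre is touched.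

**Step 9**
Reactants: 15 methyl (2Z,4S,6E,8R,10E)-8-acetoxy-2-(acetoxymethyl)-4-(methacryloyloxy)-6,10-dimethyl-12-oxo-3-(triflyloxy)dodeca-2,6,10-trienoate
Product: 17 CNP0309304.1 = (2R,6R,8S)-2,13-diacetoxy-8-(methacryloyloxy)germacra-1(10)E,4E,7(11)-trien-12,6-olide, via macrocyclic hydroxy ester 16 (not isolated)
Conditions: CrCl2 (8 equiv), NiCl2 (2 mol %), degassed DMF, rt, slow addition of 15 (final 2 mM)
Reagents that add atoms: none
Why: Intramolecular Nozaki–Hiyama–Kishi reaction: zerovalent nickel inserts into the activated C–OTf bond and transmetalation to trivalent chromium gives a β-alkoxycarbonyl vinylchromium, a β-acylvinyl anion (sp2 homoenolate, d3) equivalent whose normally electrophilic β-carbon C7 adds to the aldehyde carbon C6 to close the ten-membered ring, after which the chromium alkoxide lactonizes onto the cis methyl ester to form the butenolide; C6 is set by macrocyclic substrate control, Si-face addition to the s-trans enal placing H6 syn to H8 (predicted 6R, to be confirmed).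

**Compound list**
1 | methyl 3-hydroxypropanoate | COC(=O)CCO | starting material
2 | methyl 3-[(tert-butyldiphenylsilyl)oxy]propanoate | COC(=O)CCO[Si](c1ccccc1)(c1ccccc1)C(C)(C)C | intermediate
3 | methyl 2,2-dimethoxyacetate | COC(OC)C(=O)OC | starting material
4 | lithium (Z)-enolate of methyl 2-{[(tert-butyldiphenylsilyl)oxy]methyl}-4,4-dimethoxy-3-oxobutanoate (not isolated) | COC(OC)/C([O-])=C(\CO[Si](c1ccccc1)(c1ccccc1)C(C)(C)C)C(=O)OC.[Li+] | intermediate
5 | methyl (Z)-2-{[(tert-butyldiphenylsilyl)oxy]methyl}-4,4-dimethoxy-3-(triflyloxy)but-2-enoate | COC(OC)/C(OS(=O)(=O)C(F)(F)F)=C(\CO[Si](c1ccccc1)(c1ccccc1)C(C)(C)C)C(=O)OC | intermediate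
6 | methyl (Z)-2-{[(tert-butyldiphenylsilyl)oxy]methyl}-4-oxo-3-(triflyloxy)but-2-enoate | O=C/C(OS(=O)(=O)C(F)(F)F)=C(\CO[Si](c1ccccc1)(c1ccccc1)C(C)(C)C)C(=O)OC | intermediate
7 | 3-methylbut-2-enal (prenal) | CC(C)=CC=O | starting material
8 | (E)-tert-butyldimethyl[(3-methylbuta-1,3-dien-1-yl)oxy]silane | C=C(C)/C=C/O[Si](C)(C)C(C)(C)C | intermediate
9 | C8 trichlorosilyl ether of 10 with the enal held as its 1-chloro-1-(TBS-oxy) derivative (not isolated) | Cl[Si](Cl)(Cl)O[C@H](/C(OS(=O)(=O)C(F)(F)F)=C(\CO[Si](c1ccccc1)(c1ccccc1)C(C)(C)C)C(=O)OC)C/C(C)=C/C(Cl)O[Si](C)(C)C(C)(C)C | intermediate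
10 | methyl (2Z,4S,6E)-2-{[(tert-butyldiphenylsilyl)oxy]methyl}-4-hydroxy-6-methyl-8-oxo-3-(triflyloxy)octa-2,6-dienoate | O[C@H](/C(OS(=O)(=O)C(F)(F)F)=C(\CO[Si](c1ccccc1)(c1ccccc1)C(C)(C)C)C(=O)OC)C/C(C)=C/C=O | intermediate
11 | methyl (2Z,4S,6E)-2-{[(tert-butyldiphenylsilyl)oxy]methyl}-4-(methacryloyloxy)-6-methyl-8-oxo-3-(triflyloxy)octa-2,6-dienoate | C=C(C)C(=O)O[C@H](/C(OS(=O)(=O)C(F)(F)F)=C(\CO[Si](c1ccccc1)(c1ccccc1)C(C)(C)C)C(=O)OC)C/C(C)=C/C=O | intermediate
12 | C8 (chain) trichlorosilyl ether of 13 with the enal held as its 1-chloro-1-(TBS-oxy) derivative (not isolated) | C=C(C)C(=O)O[C@H](/C(OS(=O)(=O)C(F)(F)F)=C(\CO[Si](c1ccccc1)(c1ccccc1)C(C)(C)C)C(=O)OC)C/C(C)=C/[C@H](O[Si](Cl)(Cl)Cl)C/C(C)=C/C(Cl)O[Si](C)(C)C(C)(C)C | intermediate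
13 | methyl (2Z,4S,6E,8R,10E)-2-{[(tert-butyldiphenylsilyl)oxy]methyl}-8-hydroxy-4-(methacryloyloxy)-6,10-dimethyl-12-oxo-3-(triflyloxy)dodeca-2,6,10-trienoate | C=C(C)C(=O)O[C@H](/C(OS(=O)(=O)C(F)(F)F)=C(\CO[Si](c1ccccc1)(c1ccccc1)C(C)(C)C)C(=O)OC)C/C(C)=C/[C@H](O)C/C(C)=C/C=O | intermediate
14 | methyl (2Z,4S,6E,8R,10E)-8-hydroxy-2-(hydroxymethyl)-4-(methacryloyloxy)-6,10-dimethyl-12-oxo-3-(triflyloxy)dodeca-2,6,10-trienoate (not isolated) | C=C(C)C(=O)O[C@H](/C(OS(=O)(=O)C(F)(F)F)=C(\CO)C(=O)OC)C/C(C)=C/[C@H](O)C/C(C)=C/C=O | intermediate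
15 | methyl (2Z,4S,6E,8R,10E)-8-acetoxy-2-(acetoxymethyl)-4-(methacryloyloxy)-6,10-dimethyl-12-oxo-3-(triflyloxy)dodeca-2,6,10-trienoate | C=C(C)C(=O)O[C@H](/C(OS(=O)(=O)C(F)(F)F)=C(\COC(C)=O)C(=O)OC)C/C(C)=C/[C@H](OC(C)=O)C/C(C)=C/C=O | intermediate
16 | (E,E)-cyclodecadiene with 6R-hydroxyl, 8S-methacrylate, 2R-acetate and exocyclic C7=C11(CO2Me)(CH2OAc), ester cis to C6, held as its chromium alkoxide (not isolated) | C=C(C)C(=O)O[C@H]1C/C(C)=C/[C@H](OC(C)=O)C/C(C)=C/[C@@H](O)/C1=C(\C(=O)OC)COC(C)=O | intermediate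
17 | CNP0309304.1, (2R,6R,8S)-2,13-diacetoxy-8-(methacryloyloxy)germacra-1(10)E,4E,7(11)-trien-12,6-olide | C=C(C)C(=O)O[C@H]1C/C(C)=C/[C@H](OC(C)=O)C/C(C)=C/[C@H]2OC(=O)C(COC(C)=O)=C12 | target

**Step count**
Total: 9 steps. Longest linear sequence: 8 steps (1, 2, 3, 5, 6, 7, 8, 9); step 4 is the side branch.

**Three steps most likely to fail**

Step 9 (ring closure). The vinylchromium carries an allylic methacrylate on C8 that could be lost by β-elimination (allene) or migrate to the new C6 alkoxide, the ring may oligomerize, and the C6 configuration rests on an unverified conformational prediction. The fallback sets out from 10 and comes back at 17; it keeps the same ring-closing bond but carries C8 as an ether through the cyclization and acylates last. Compound 10 is etherified with 4-methoxybenzyl trichloroacetimidate and catalytic Sc(OTf)3 to give the PMB ether enal F6. The second vinylogous aldol addition (as in step 7) gives the PMB ether hydroxy enal F7. HF·pyridine followed by Ac2O/DMAP (as in step 8) gives the PMB ether diacetate F8. CrCl2/NiCl2 cyclization gives the 8-O-PMB macrocyclic lactone F9, a substrate with no acyl group next to the vinylmetal and a different conformational bias. DDQ in wet CH2Cl2 releases the 8-hydroxy lactone F10, and methacrylic anhydride/DMAP gives 17.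

Step 7 (second vinylogous aldol). Substrate and product are both β-methyl enals, so the step depends on the in-flask masking of the product; without it double addition would cap the yield, and aldehyde-derived dienol silanes are untested with this catalyst. The fallback sets out from 11 and comes back at 13; it moves the nucleophile to the amide oxidation level so that the product cannot react again. 3-Methylbut-2-enoyl chloride and morpholine give 4-(3-methylbut-2-enoyl)morpholine F3. KN(SiMe3)2 and TBSCl convert it into the N,O-silyl dienolate F4. The SiCl4/(R,R)-bisphosphoramide vinylogous aldol addition of F4 to 11 gives the δ-hydroxy enamide F5. Cp2Zr(H)Cl in THF at rt reduces the tertiary amide, but not the esters, to the aldehyde, giving 13.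

Step 5 (first vinylogous aldol). Aldehyde 6 is hindered and unusual (α-triflyloxy, fully substituted alkene), so rate and enantioselectivity are uncertain. The fallback sets out from 6 (with 8) and comes back at 11; it replaces asymmetric catalysis by resolution merged with the acylation. BF3·OEt2-promoted vinylogous Mukaiyama aldol addition in CH2Cl2 at −78 °C, with 6 in excess, gives the racemic hydroxy enal F1. Acylative kinetic resolution with methacrylic anhydride, i-Pr2NEt and catalytic (S)-benzotetramisole (the antipode if the selectivity is reversed) acylates the 4S alcohol to give 11 directly and leaves the (4R)-hydroxy enal F2, which is separated.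

**Further compounds**
F1 | step 5 | racemic methyl (2Z,6E)-2-{[(tert-butyldiphenylsilyl)oxy]methyl}-4-hydroxy-6-methyl-8-oxo-3-(triflyloxy)octa-2,6-dienoate | OC(/C(OS(=O)(=O)C(F)(F)F)=C(\CO[Si](c1ccccc1)(c1ccccc1)C(C)(C)C)C(=O)OC)C/C(C)=C/C=O
F2 | step 5 | methyl (2Z,4R,6E)-2-{[(tert-butyldiphenylsilyl)oxy]methyl}-4-hydroxy-6-methyl-8-oxo-3-(triflyloxy)octa-2,6-dienoate | O[C@@H](/C(OS(=O)(=O)C(F)(F)F)=C(\CO[Si](c1ccccc1)(c1ccccc1)C(C)(C)C)C(=O)OC)C/C(C)=C/C=O
F3 | step 7 | 4-(3-methylbut-2-enoyl)morpholine | CC(C)=CC(=O)N1CCOCC1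
F4 | step 7 | 4-{1-[(tert-butyldimethylsilyl)oxy]-3-methylbuta-1,3-dien-1-yl}morpholine | C=C(C)C=C(O[Si](C)(C)C(C)(C)C)N1CCOCC1
F5 | step 7 | methyl (2Z,4S,6E,8R,10E)-2-{[(tert-butyldiphenylsilyl)oxy]methyl}-8-hydroxy-4-(methacryloyloxy)-6,10-dimethyl-12-(morpholin-4-yl)-12-oxo-3-(triflyloxy)dodeca-2,6,10-trienoate | C=C(C)C(=O)O[C@H](/C(OS(=O)(=O)C(F)(F)F)=C(\CO[Si](c1ccccc1)(c1ccccc1)C(C)(C)C)C(=O)OC)C/C(C)=C/[C@H](O)C/C(C)=C/C(=O)N1CCOCC1
F6 | step 9 | methyl (2Z,4S,6E)-2-{[(tert-butyldiphenylsilyl)oxy]methyl}-4-[(4-methoxybenzyl)oxy]-6-methyl-8-oxo-3-(triflyloxy)octa-2,6-dienoate | COc1ccc(CO[C@H](/C(OS(=O)(=O)C(F)(F)F)=C(\CO[Si](c2ccccc2)(c2ccccc2)C(C)(C)C)C(=O)OC)C/C(C)=C/C=O)cc1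
F7 | step 9 | methyl (2Z,4S,6E,8R,10E)-2-{[(tert-butyldiphenylsilyl)oxy]methyl}-8-hydroxy-4-[(4-methoxybenzyl)oxy]-6,10-dimethyl-12-oxo-3-(triflyloxy)dodeca-2,6,10-trienoate | COc1ccc(CO[C@H](/C(OS(=O)(=O)C(F)(F)F)=C(\CO[Si](c2ccccc2)(c2ccccc2)C(C)(C)C)C(=O)OC)C/C(C)=C/[C@H](O)C/C(C)=C/C=O)cc1
F8 | step 9 | methyl (2Z,4S,6E,8R,10E)-8-acetoxy-2-(acetoxymethyl)-4-[(4-methoxybenzyl)oxy]-6,10-dimethyl-12-oxo-3-(triflyloxy)dodeca-2,6,10-trienoate | COc1ccc(CO[C@H](/C(OS(=O)(=O)C(F)(F)F)=C(\COC(C)=O)C(=O)OC)C/C(C)=C/[C@H](OC(C)=O)C/C(C)=C/C=O)cc1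
F9 | step 9 | (2R,6R,8S)-2,13-diacetoxy-8-[(4-methoxybenzyl)oxy]germacra-1(10)E,4E,7(11)-trien-12,6-olide | COc1ccc(CO[C@H]2C/C(C)=C/[C@H](OC(C)=O)C/C(C)=C/[C@H]3OC(=O)C(COC(C)=O)=C23)cc1
F10 | step 9 | (2R,6R,8S)-2,13-diacetoxy-8-hydroxygermacra-1(10)E,4E,7(11)-trien-12,6-olide | O[C@H]1C/C(C)=C/[C@H](OC(C)=O)C/C(C)=C/[C@H]2OC(=O)C(COC(C)=O)=C12
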